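**Retrosynthetic overview**
1. The vanillate ester is made last, on the C-6 hydroxyl of a cis-6,9-diol whose less hindered C-9 hydroxyl is silylated.
2. The cis-ene-1,4-diol comes from singlet-oxygen [4+2] addition to the ring diene of a bicyclic dienol, anti to the angular methyl.
3. The C-4 carbinol comes from isopropyl Grignard addition to a trans-fused ketone; the C-1 quaternary methyl comes from an enantioselective conjugate methylation of an achiral azulenone.
4. The azulenone comes from an intramolecular Buchner ring expansion of a p-tolyl diazoketone: the cyclopentanone and the seven-membered ring form together, and the para-methyl becomes the C-8 methyl.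
5. Ring order: five- and seven-membered rings together in step 2; no ring is formed afterwards.

Assumption: positions in the text use daucane numbering (C-1 angular-methyl carbon, C-4 isopropyl carbinol, C-5 ring-fusion CH, C-6 ester carbon, C-7=C-8(CH3), C-9 free carbinol, C-10 CH2; β = face of the angular methyl), compound names use azulene numbering, and the target SMILES is read as (3R,3aS,4S,7S,8aR).

Step 1
Reactants: 1 3-(4-methylphenyl)propanoic acid
Product: 3 1-diazo-4-(4-methylphenyl)butan-2-one, via acid chloride 2 (not isolated)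
Conditions: (COCl)2, DMF (cat.), CH2Cl2, 0 °C to rt; then CH2N2, Et3N, Et2O, 0 °C
Reagents that add atoms: diazomethane, C=[N+]=[N-]
Why: Acyl chloride formation followed by C-acylation of diazomethane (Arndt–Eistert-type diazoketone synthesis), with Et3N taking up the HCl so that no chloromethyl ketone forms; no stereocentre is created.

Step 2
Reactants: 3 1-diazo-4-(4-methylphenyl)butan-2-one
Product: 6 6-methyl-3,4-dihydroazulen-1(2H)-one, via norcaradiene 4 (not isolated), via 8aH-azulenone 5 (not isolated)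
Conditions: Rh2(OAc)4 (1 mol %), CH2Cl2, reflux, slow addition; then Et3N, rt
Reagents that add atoms: none
Why: Intramolecular Buchner reaction: the rhodium carbene adds across the ipso/ortho bond of the tolyl ring, closing the cyclopentanone and a cyclopropane at once, norcaradiene 4 opens by 6π-electrocyclic ring opening to cycloheptatriene 5, and Et3N shifts the doubly activated ring-fusion hydrogen to give the cross-conjugated trienone in which the former para-methyl sits on C-8 and the former ipso carbon (C-1) is the enone β-carbon; the product is achiral.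

Step 3
Reactants: 6 6-methyl-3,4-dihydroazulen-1(2H)-one
Product: 8 (3aR,8aR)-3a,6-dimethyl-3,3a,4,8a-tetrahydroazulen-1(2H)-one, via aluminium trienolate 7 (not isolated)
Conditions: Me3Al, Cu(O2CC4H3S) (copper thiophene-2-carboxylate, 5 mol %), O,O'-1,1'-binaphthyl-2,2'-diyl N,N-bis(1-phenylethyl)phosphoramidite (10 mol %, all-like diastereomer, enantiomer giving 8), Et2O, −30 °C; then 2,6-di-tert-butyl-4-methylphenol, −78 °C
Reagents that add atoms: trimethylaluminium, C[Al](C)C
Why: Proposed new method: copper-catalysed enantioselective conjugate addition of Me3Al to a tetrasubstituted enone, in which C-1 is the only carbon whose attack gives an oxygen-stabilised trienolate (regiochemistry fixed), the phosphoramidite–methylcopper complex selects the enone face (the ligand antipode that makes C-1 R is used, to be confirmed on the first run), and kinetic α-protonation of the nearly flat trienolate 7 by the bulky phenol occurs anti to the new pseudo-axial methyl to give the trans ring fusion at C-5; the closest known reaction is the phosphoramidite/copper-catalysed Me3Al addition to β,β-disubstituted cyclopentenones that forms quaternary centres.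

Step 4
Reactants: 8 (3aR,8aR)-3a,6-dimethyl-3,3a,4,8a-tetrahydroazulen-1(2H)-one (used crude)
Product: 9 (3R,3aR,8aR)-6,8a-dimethyl-3-(propan-2-yl)-1,2,3,3a,8,8a-hexahydroazulen-3-ol
Conditions: i-PrMgCl, LaCl3·2LiCl, THF, −20 °C
Reagents that add atoms: isopropylmagnesium chloride, CC(C)[Mg]Cl
Why: Grignard 1,2-addition promoted by LaCl3·2LiCl (which suppresses enolisation of the acidic α-hydrogen and β-hydride reduction): the nucleophile enters the cyclopentanone from the face of H-5, away from the adjacent C-5–C-6 bond and the 1,3-related angular methyl, so the tertiary hydroxyl ends up cis to that methyl (C-4 R).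

Step 5
Reactants: 9 (3R,3aR,8aR)-6,8a-dimethyl-3-(propan-2-yl)-1,2,3,3a,8,8a-hexahydroazulen-3-ol
Product: 11 (3R,3aS,4S,7S,8aR)-6,8a-dimethyl-3-(propan-2-yl)-1,2,3,3a,4,7,8,8a-octahydroazulene-3,4,7-triol, via endoperoxide 10 (not isolated)
Conditions: O2, hν (visible), 5,10,15,20-tetraphenylporphyrin (cat.), CH2Cl2–MeOH, −30 °C; then Zn, AcOH, 0 °C
Reagents that add atoms: dioxygen, O=O
Why: Photooxygenation: singlet-oxygen [4+2] cycloaddition to the s-cis ring diene takes place on the face opposite the pseudo-axial angular methyl that overhangs the diene, and reductive O–O cleavage by zinc leaves both C–O bonds intact, so the cis-6,9-diol has both hydroxyls anti to the methyl (C-6 S, C-9 S).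

Step 6
Reactants: 11 (3R,3aS,4S,7S,8aR)-6,8a-dimethyl-3-(propan-2-yl)-1,2,3,3a,4,7,8,8a-octahydroazulene-3,4,7-triol
Product: 12 (3R,3aS,4S,7S,8aR)-7-[(tert-butyldimethylsilyl)oxy]-6,8a-dimethyl-3-(propan-2-yl)-1,2,3,3a,4,7,8,8a-octahydroazulene-3,4-diol
Conditions: TBSCl (1.1 equiv), imidazole, DMF, 0 °C
Reagents that add atoms: tert-butyldimethylsilyl chloride, CC(C)(C)[Si](C)(C)Cl
Why: Sterically controlled monosilylation: the C-9 hydroxyl (next to a ring CH2) reacts much faster than the C-6 hydroxyl, which sits beside the fully substituted C-5/C-4 region, and the tertiary hydroxyl is inert; no stereocentre is affected.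

Step 7
Reactants: 12 (3R,3aS,4S,7S,8aR)-7-[(tert-butyldimethylsilyl)oxy]-6,8a-dimethyl-3-(propan-2-yl)-1,2,3,3a,4,7,8,8a-octahydroazulene-3,4-diol; 13 4-acetoxy-3-methoxybenzoic acid
Product: 15 (3R,3aS,4S,7S,8aR)-7-[(tert-butyldimethylsilyl)oxy]-3-hydroxy-6,8a-dimethyl-3-(propan-2-yl)-1,2,3,3a,4,7,8,8a-octahydroazulen-4-yl 4-acetoxy-3-methoxybenzoate, via O-acylisourea 14 (not isolated)
Conditions: DCC, DMAP (cat.), CH2Cl2, rt
Reagents that add atoms: none
Why: Steglich esterification acylates the only free secondary hydroxyl at oxygen, so C-6 keeps its configuration, and the hindered C-6 hydroxyl of daucane diols is known to accept aroyl groups under these conditions.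

Step 8
Reactants: 15 (3R,3aS,4S,7S,8aR)-7-[(tert-butyldimethylsilyl)oxy]-3-hydroxy-6,8a-dimethyl-3-(propan-2-yl)-1,2,3,3a,4,7,8,8a-octahydroazulen-4-yl 4-acetoxy-3-methoxybenzoate
Product: 17 (3R,3aS,4S,7S,8aR)-3,7-dihydroxy-6,8a-dimethyl-3-(propan-2-yl)-1,2,3,3a,4,7,8,8a-octahydroazulen-4-yl 4-hydroxy-3-methoxybenzoate, via silyl ether phenol 16 (not isolated)
Conditions: pyrrolidine, THF, rt; then HF·pyridine, 0 °C to rt
Reagents that add atoms: none
Why: Aminolysis of the aryl acetate (an active ester) by pyrrolidine spares the hindered vanillate, and fluoride-mediated silyl ether cleavage frees the C-9 hydroxyl; no stereocentre is touched.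

**Compound list**
1 | 3-(4-methylphenyl)propanoic acid | Cc1ccc(CCC(=O)O)cc1 | starting material
2 | 3-(4-methylphenyl)propanoyl chloride | Cc1ccc(CCC(=O)Cl)cc1 | intermediate
3 | 1-diazo-4-(4-methylphenyl)butan-2-one | Cc1ccc(CCC(=O)C=[N+]=[N-])cc1 | intermediate
4 | 8-methyltricyclo[4.4.0.0(1,5)]deca-7,9-dien-4-one (norcaradiene, racemic) | O=C1CCC23C=CC(C)=CC2C13 | intermediate
5 | 6-methyl-3,8a-dihydroazulen-1(2H)-one (racemic) | O=C1CCC2=CC=C(C)C=CC12 | intermediate
6 | 6-methyl-3,4-dihydroazulen-1(2H)-one | O=C1CCC2=C1C=CC(C)=CC2 | intermediate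
7 | dimethylaluminium (3aR)-3a,6-dimethyl-2,3,3a,4-tetrahydroazulen-1-olate | C[Al](C)OC1=C2C=CC(C)=CC[C@@]2(C)CC1 | intermediate
8 | (3aR,8aR)-3a,6-dimethyl-3,3a,4,8a-tetrahydroazulen-1(2H)-one (trans-fused) | CC1=CC[C@@]2(C)CCC(=O)[C@@H]2C=C1 | intermediate
9 | (3R,3aR,8aR)-6,8a-dimethyl-3-(propan-2-yl)-1,2,3,3a,8,8a-hexahydroazulen-3-ol | CC1=CC[C@@]2(C)CC[C@@](O)(C(C)C)[C@@H]2C=C1 | intermediate
10 | (3R,3aS,4S,7S,8aR)-6,8a-dimethyl-3-(propan-2-yl)-1,2,3,3a,4,7,8,8a-octahydro-4,7-epidioxyazulen-3-ol (6α,9α-endoperoxide) | O1[C@H]2C=C(C)[C@@H](O1)C[C@@]3(C)CC[C@@](O)(C(C)C)[C@H]23 | intermediate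
11 | (3R,3aS,4S,7S,8aR)-6,8a-dimethyl-3-(propan-2-yl)-1,2,3,3a,4,7,8,8a-octahydroazulene-3,4,7-triol | O[C@H]1C=C(C)[C@@H](O)C[C@@]2(C)CC[C@@](O)(C(C)C)[C@H]12 | intermediate
12 | (3R,3aS,4S,7S,8aR)-7-[(tert-butyldimethylsilyl)oxy]-6,8a-dimethyl-3-(propan-2-yl)-1,2,3,3a,4,7,8,8a-octahydroazulene-3,4-diol | O[C@H]1C=C(C)[C@@H](O[Si](C)(C)C(C)(C)C)C[C@@]2(C)CC[C@@](O)(C(C)C)[C@H]12 | intermediate
13 | 4-acetoxy-3-methoxybenzoic acid | COc1cc(C(=O)O)ccc1OC(C)=O | starting material
14 | O-(4-acetoxy-3-methoxybenzoyl)-N,N'-dicyclohexylisourea | COc1cc(C(=O)OC(=NC2CCCCC2)NC2CCCCC2)ccc1OC(C)=O | intermediate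
15 | (3R,3aS,4S,7S,8aR)-7-[(tert-butyldimethylsilyl)oxy]-3-hydroxy-6,8a-dimethyl-3-(propan-2-yl)-1,2,3,3a,4,7,8,8a-octahydroazulen-4-yl 4-acetoxy-3-methoxybenzoate | COc1cc(C(=O)O[C@H]2C=C(C)[C@@H](O[Si](C)(C)C(C)(C)C)C[C@@]3(C)CC[C@@](O)(C(C)C)[C@H]23)ccc1OC(C)=O | intermediate
16 | (3R,3aS,4S,7S,8aR)-7-[(tert-butyldimethylsilyl)oxy]-3-hydroxy-6,8a-dimethyl-3-(propan-2-yl)-1,2,3,3a,4,7,8,8a-octahydroazulen-4-yl 4-hydroxy-3-methoxybenzoate | COc1cc(C(=O)O[C@H]2C=C(C)[C@@H](O[Si](C)(C)C(C)(C)C)C[C@@]3(C)CC[C@@](O)(C(C)C)[C@H]23)ccc1O | intermediate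
17 | (3R,3aS,4S,7S,8aR)-3,7-dihydroxy-6,8a-dimethyl-3-(propan-2-yl)-1,2,3,3a,4,7,8,8a-octahydroazulen-4-yl 4-hydroxy-3-methoxybenzoate (CNP0189996.2) | COc1cc(C(=O)O[C@H]2C=C(C)[C@@H](O)C[C@@]3(C)CC[C@@](O)(C(C)C)[C@H]23)ccc1O | target

**Totals**
Total step count: 8. Longest linear sequence: 8 steps (1 to 17); 13 is bought.

**Three steps most likely to fail**

Step 3. The enone is tetrasubstituted, so the catalytic conjugate methylation may be slow or poorly enantioselective, and the ring-fusion hydrogen is set by a kinetic protonation. The fallback sets out from 6 and comes back at 8. Asymmetric 1,2-reduction of 6 with catecholborane and (R)-2-methyl-CBS-oxazaborolidine gives (S)-6-methyl-1,2,3,4-tetrahydroazulen-1-ol F1. Its hydroxyl directs a Simmons–Smith cyclopropanation (Et2Zn, CH2I2) onto its own face of the neighbouring tetrasubstituted alkene, giving the syn cyclopropyl carbinol 6-methyl-1,2,3,4-tetrahydro-3a,8a-methanoazulen-1-ol F2. Dess–Martin oxidation gives the cyclopropyl ketone 6-methyl-3,4-dihydro-3a,8a-methanoazulen-1(2H)-one F3. SmI2 (THF–HMPA, t-BuOH) then cleaves the external cyclopropane bond that overlaps with the ketyl, which turns the CH2 bridge into the angular methyl; protonation of the samarium enolate with the same bulky phenol gives 8.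

Step 4. The α-hydrogen of 8 is both α-keto and allylic, so enolisation or isomerisation to the conjugated dienone can compete with addition, and the facial selectivity depends on the ring fusion. The fallback sets out from 8 and comes back at 11. Ketone 8 is photooxygenated first (O2, hν, tetraphenylporphyrin) to the keto endoperoxide 6α,9α-epidioxy-5α-H-dauc-7-en-4-one F4, which Zn/AcOH reduces to the keto diol 6α,9α-dihydroxy-5α-H-dauc-7-en-4-one F5. In F5 the α-hydrogen is no longer allylic. Excess i-PrMgCl with LaCl3·2LiCl then adds to the C-4 carbonyl, which is chelated by the C-6 magnesium alkoxide, again anti to the angular methyl, and gives triol 11 directly.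

Step 6. The two secondary allylic hydroxyls may not differ enough for clean monosilylation. The fallback sets out from 9 and comes back at 12. The crude endoperoxide 10 made from 9 is treated with Et3N instead of zinc (Kornblum–DeLaMare rearrangement). Loss of H-6 (H-9 is shielded by the syn-axial methyl) gives the hydroxy enone 4β,9α-dihydroxy-5α-H-dauc-7-en-6-one F6. Its only secondary hydroxyl (C-9) is silylated with TBSCl and imidazole to the silyl ether 9α-(tert-butyldimethylsilyloxy)-4β-hydroxy-5α-H-dauc-7-en-6-one F7. Hydroxyl-directed reduction with Me4NBH(OAc)3, in which the tertiary C-4 hydroxyl delivers hydride to the β-face (1,3-anti), gives the 6α-alcohol 12.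

**Further compounds**
F1 | step 3 | (S)-6-methyl-1,2,3,4-tetrahydroazulen-1-ol | CC1=CCC2=C(C=C1)[C@@H](O)CC2
F2 | step 3 | 6-methyl-1,2,3,4-tetrahydro-3a,8a-methanoazulen-1-ol with the CH2 bridge syn to the hydroxyl | CC1=CC[C@]23C[C@@]2(C=C1)[C@@H](O)CC3
F3 | step 3 | 6-methyl-3,4-dihydro-3a,8a-methanoazulen-1(2H)-one with the CH2 bridge on the face of the future angular methyl | CC1=CC[C@]23C[C@@]2(C=C1)C(=O)CC3
F4 | step 4 | 6α,9α-epidioxy-5α-H-dauc-7-en-4-one | O1[C@H]2C=C(C)[C@@H](O1)C[C@@]3(C)CCC(=O)[C@H]23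
F5 | step 4 | 6α,9α-dihydroxy-5α-H-dauc-7-en-4-one | O[C@H]1C=C(C)[C@@H](O)C[C@@]2(C)CCC(=O)[C@H]12
F6 | step 6 | 4β,9α-dihydroxy-5α-H-dauc-7-en-6-one | O=C1C=C(C)[C@@H](O)C[C@@]2(C)CC[C@@](O)(C(C)C)[C@H]12
F7 | step 6 | 9α-(tert-butyldimethylsilyloxy)-4β-hydroxy-5α-H-dauc-7-en-6-one | O=C1C=C(C)[C@@H](O[Si](C)(C)C(C)(C)C)C[C@@]2(C)CC[C@@](O)(C(C)C)[C@H]12
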